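**Plan**

- The retrosynthesis first cuts the two methylene bridges at ring B: the CH2–ring B bond of the B–C bridge, and both bonds of the A–B bridge CH2 (which comes from an iminium salt). This gives ring A, ring B and ring C as separate pieces.
- Ring C is cut at O1–C2 of the pyran (back to a prenyl phenol), at C8–C(=O) (back to an O-butanoate), and then in the benzene ring at C8a–C4a, C5–C6 and C8–C8a (back to a cyclobutenone and a siloxyalkyne).
- Feature that makes this possible: ring C (C4a, C5, C6, C7, C8, C8a of the chromene) is a fully substituted phloroglucinol whose three oxygens have different fates, only the one on C8a entering the pyran. The benzannulation delivers this pattern directly: free OH on C8a between the prenyl carbon C4a and the open C8, silyl ethers on C5 and C7, the CH2OMe arm on C6.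
- Ring A is cut at the two ring bonds leaving the carbonyls on its quaternary carbon (dianion acylation, then Claisen closure), back to acetylacetone and a methyl(geranyl)malonate.
- Forward order: benzene ring of ring C (step 5), pyran (step 8), union with ring B (step 11); ring A is closed separately (step 16) and joined last (step 17).
- Stereochemistry: the single quaternary stereocentre is set by catalyst-controlled asymmetric phase-transfer geranylation of a mixed methylmalonate (step 14). Its two esters are used in a fixed order so the configuration reaches ring A as R. The 2E alkene comes in with geranyl bromide.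

Key step: step 5

Assumption: ring A is written in the enol tautomer of the target SMILES, and the descriptor R refers to that tautomer.
Assumption: the (S,S)-catalyst of step 14 is taken to give the (S)-malonate 28, as in allylations of the same malonate; if geranyl bromide reacts with the opposite sense, the (R,R)-catalyst is used and nothing else changes.

**Route**

Step 1
Reactants: 1 methyl methoxyacetate
Product: 3 triisopropyl[(3-methoxyprop-1-yn-1-yl)oxy]silane, via lithium ynolate 2 (not isolated)
Conditions: CH2Br2, LiTMP (lithium 2,2,6,6-tetramethylpiperidide), THF, −78 °C; LiHMDS (LiN(SiMe3)2); n-BuLi, −78 → 20 °C; TIPSCl, −78 °C → rt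
Reagents that add atoms: dibromomethane, BrCBr; triisopropylsilyl chloride, CC(C)[Si](Cl)(C(C)C)C(C)C
Why: Kowalski ester homologation, in which LiCHBr2 adds to the ester at −78 °C, base and bromine–lithium exchange give a carbenoid that rearranges to ynolate 2, and the bulky silyl chloride traps it on oxygen; β-amino ynolates made this way from α-amino esters are known to survive, so loss of methoxide from 2 is not expected in the cold.

Step 2
Reactants: 3 triisopropyl[(3-methoxyprop-1-yn-1-yl)oxy]silane
Product: 4 4,4-dichloro-2-(methoxymethyl)-3-(triisopropylsilyloxy)cyclobut-2-en-1-one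
Conditions: Cl3CCOCl, Zn–Cu couple, Et2O–DME, 0 °C → rt
Reagents that add atoms: trichloroacetyl chloride, ClC(=O)C(Cl)(Cl)Cl
Why: Ketene–alkyne [2+2] cycloaddition in which the nucleophilic CH2OMe-bearing carbon of 3 attacks the carbonyl carbon of dichloroketene, fixing the 2-alkyl-3-siloxy pattern, while DME ties up ZnCl2 so the siloxyalkyne is not exposed to a free Lewis acid.

Step 3
Reactants: 4 4,4-dichloro-2-(methoxymethyl)-3-(triisopropylsilyloxy)cyclobut-2-en-1-one
Product: 5 2-(methoxymethyl)-3-(triisopropylsilyloxy)cyclobut-2-en-1-one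
Conditions: Zn dust, TMEDA, AcOH, EtOH, 0 °C
Reagents that add atoms: none
Why: Reductive dechlorination of an α,α-dichloroketone by zinc through its zinc enolate, run cold and buffered by TMEDA so that the bulky triisopropylsilyl vinylogous ester is not solvolysed.

Step 4
Reactants: 6 ethyl 4-methylpent-3-enoate
Product: 8 triisopropyl[(5-methylhex-4-en-1-yn-1-yl)oxy]silane, via lithium ynolate 7 (not isolated)
Conditions: CH2Br2, LiTMP (lithium 2,2,6,6-tetramethylpiperidide), THF, −78 °C; LiHMDS (LiN(SiMe3)2); n-BuLi, −78 → 20 °C; TIPSCl, −78 °C → rt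
Reagents that add atoms: dibromomethane, BrCBr; triisopropylsilyl chloride, CC(C)[Si](Cl)(C(C)C)C(C)C
Why: Kowalski ester homologation and O-silylation as in step 1, with addition of LiCHBr2 at −78 °C expected to precede deprotonation of the β,γ-unsaturated ester so that the trisubstituted alkene stays out of conjugation.

Step 5
Reactants: 5 2-(methoxymethyl)-3-(triisopropylsilyloxy)cyclobut-2-en-1-one; 8 triisopropyl[(5-methylhex-4-en-1-yn-1-yl)oxy]silane
Product: 13 4-(methoxymethyl)-2-(3-methylbut-2-en-1-yl)-3,5-bis(triisopropylsilyloxy)phenol, via siloxy vinylketene 9 (not isolated), via vinylcyclobutenone 10 (not isolated), via dienylketene 11 (not isolated), via cyclohexadienone 12 (not isolated)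
Conditions: 8 (1.2 equiv), degassed toluene, 80 → 110 °C
Reagents that add atoms: none
Why: Heating should open cyclobutenone 5 by a conrotatory 4π electrocyclic reaction (breaking the future C8–C8a bond) to vinylketene 9, which the electron-rich siloxyalkyne 8 captures in a [2+2] cycloaddition that forms C8a–C4a and C5–C6 and gives vinylcyclobutenone 10. A second 4π opening gives dienylketene 11, whose 6π electrocyclisation re-forms C8–C8a and closes ring C as cyclohexa-2,4-dienone 12, and enolisation then gives phenol 13. The closest known reaction type is the Danheiser benzannulation of cyclobutenones with trialkylsiloxyalkynes, here with a 3-siloxy in place of a 3-alkyl cyclobutenone. The only ring closed is the carbocycle, by a thermally allowed disrotatory 6π closure of a dienylketene whose ketene and vinyl ends are cis, and no stereocentre is created. The step needs head-to-tail regiochemistry in the ketene–alkyne union, which the polarisation of 8 secures: its nucleophilic prenyl-bearing carbon bonds to the ketene carbonyl carbon, so the prenyl group ends up beside the one free hydroxyl (C8a) while the oxygens on C5 and C7 remain silyl ethers. A slight excess of 8 at moderate dilution should limit ketene dimerisation and acylation of 13 by 9.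

Step 6
Reactants: 13 4-(methoxymethyl)-2-(3-methylbut-2-en-1-yl)-3,5-bis(triisopropylsilyloxy)phenol
Product: 14 4-(methoxymethyl)-2-(3-methylbut-2-en-1-yl)-3,5-bis(triisopropylsilyloxy)phenyl butanoate
Conditions: butyryl chloride, Et3N, DMAP (cat.), CH2Cl2, 0 °C
Reagents that add atoms: butyryl chloride, CCCC(Cl)=O
Why: DMAP-catalysed acylation of the only free phenol places the butanoyl group on the C8a oxygen, from which it can be moved to C8.

Step 7
Reactants: 14 4-(methoxymethyl)-2-(3-methylbut-2-en-1-yl)-3,5-bis(triisopropylsilyloxy)phenyl butanoate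
Product: 15 1-[2-hydroxy-5-(methoxymethyl)-3-(3-methylbut-2-en-1-yl)-4,6-bis(triisopropylsilyloxy)phenyl]butan-1-one
Conditions: hν (254 nm), degassed cyclohexane, rt
Reagents that add atoms: none
Why: Photo-Fries rearrangement, in which the excited ester cleaves at the ArO–acyl bond to a caged aryloxyl/butanoyl radical pair that recombines at the only unsubstituted ortho carbon (C8, since C6 and C4a are blocked) to a hydrogen-bonded and therefore photostable o-hydroxy ketone, under neutral conditions that spare the silyl ethers, the benzylic ether and the prenyl group that a Lewis-acid Fries reaction would attack.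

Step 8
Reactants: 15 1-[2-hydroxy-5-(methoxymethyl)-3-(3-methylbut-2-en-1-yl)-4,6-bis(triisopropylsilyloxy)phenyl]butan-1-one
Product: 18 1-[6-(methoxymethyl)-2,2-dimethyl-5,7-bis(triisopropylsilyloxy)-2H-chromen-8-yl]butan-1-one, via selenide 16 (not isolated), via selenoxide 17 (not isolated)
Conditions: PhSeCl, pyridine, CH2Cl2, −78 → 0 °C; then 30% aq. H2O2, 0 °C → rt
Reagents that add atoms: none
Why: Selenoetherification then selenoxide syn-elimination, in which the seleniranium ion of the prenyl alkene is opened 6-endo at its tertiary carbon by the only free hydroxyl (on C8a) and the selenoxide eliminates towards C4, the only β-carbon bearing hydrogen, so the 2,2-dimethylchromene forms without an oxidant that could attack the electron-rich benzylic ether.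

Step 9
Reactants: 18 1-[6-(methoxymethyl)-2,2-dimethyl-5,7-bis(triisopropylsilyloxy)-2H-chromen-8-yl]butan-1-one
Product: 19 1-[5,7-dihydroxy-6-(methoxymethyl)-2,2-dimethyl-2H-chromen-8-yl]butan-1-one
Conditions: TBAF (Bu4NF), AcOH, THF, 0 °C
Reagents that add atoms: none
Why: Fluoride cleaves both aryl silyl ethers, and the acetic acid buffer keeps the liberated phenoxides from expelling methoxide prematurely.

Step 10
Reactants: 20 phloroglucinol (benzene-1,3,5-triol)
Product: 21 1-(2,4,6-trihydroxyphenyl)butan-1-one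
Conditions: butyryl chloride, AlCl3, PhNO2–CH2Cl2, 0 → 50 °C; aq. HCl work-up
Reagents that add atoms: butyryl chloride, CCCC(Cl)=O
Why: Friedel–Crafts acylation of phloroglucinol should stop after one acylation because the chelated ketone deactivates the ring.

Step 11
Reactants: 19 1-[5,7-dihydroxy-6-(methoxymethyl)-2,2-dimethyl-2H-chromen-8-yl]butan-1-one; 21 1-(2,4,6-trihydroxyphenyl)butan-1-one
Product: 23 1-[3-[(8-butanoyl-5,7-dihydroxy-2,2-dimethyl-2H-chromen-6-yl)methyl]-2,4,6-trihydroxyphenyl]butan-1-one, via o-quinone methide 22 (not isolated)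
Conditions: 21 (3 equiv), PPTS (pyridinium p-toluenesulfonate, cat.), 1,4-dioxane, 60 °C
Reagents that add atoms: none
Why: Weak acid promotes loss of methanol from the o-hydroxybenzyl ether to o-quinone methide 22, which a free ring carbon of 21 captures (Michael-type Friedel–Crafts alkylation); ring C has no free carbon and cannot self-condense, excess 21 suppresses double alkylation, and the weak acid should leave the chromene alkene unprotonated.

Step 12
Reactants: 24 2,2,5-trimethyl-1,3-dioxane-4,6-dione
Product: 25 3-tert-butoxy-2-methyl-3-oxopropanoic acid (racemic)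
Conditions: t-BuOH, reflux
Reagents that add atoms: tert-butanol, CC(C)(C)O
Why: Alcoholysis of the cyclic acylal (addition and ring opening with loss of acetone) gives the malonic half ester.

Step 13
Reactants: 25 3-tert-butoxy-2-methyl-3-oxopropanoic acid
Product: 26 1-tert-butyl 3-(2,2-diphenylethyl) 2-methylpropanedioate (racemic)
Conditions: 2,2-diphenylethanol, DCC, DMAP (cat.), CH2Cl2, 0 °C → rt
Reagents that add atoms: 2,2-diphenylethanol, OCC(c1ccccc1)c1ccccc1
Why: Steglich esterification joins the acid to the primary alcohol under neutral conditions that leave the tert-butyl ester intact.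

Step 14
Reactants: 26 1-tert-butyl 3-(2,2-diphenylethyl) 2-methylpropanedioate; 27 geranyl bromide ((2E)-1-bromo-3,7-dimethylocta-2,6-diene)
Product: 28 1-tert-butyl 3-(2,2-diphenylethyl) (2S)-2-[(2E)-3,7-dimethylocta-2,6-dien-1-yl]-2-methylpropanedioate
Conditions: (S,S)-2,6-bis(3,4,5-trifluorophenyl)-4,4'-spirobi[4,5-dihydro-3H-dinaphtho[2,1-c:1',2'-e]azepinium] bromide (5 mol %), 50% aq. KOH, toluene, −40 °C
Reagents that add atoms: none
Why: Asymmetric phase-transfer alkylation, in which the chiral N-spiro ammonium cation pairs with the malonate enolate and exposes one enantiotopic face to SN2 attack on geranyl bromide, a reaction type established for this tert-butyl/2,2-diphenylethyl methylmalonate with allylic bromides; this sets the only stereocentre (S, by catalyst control) and the E-alkene is carried in from 27.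

Step 15
Reactants: 28 1-tert-butyl 3-(2,2-diphenylethyl) (2S)-2-[(2E)-3,7-dimethylocta-2,6-dien-1-yl]-2-methylpropanedioate
Product: 30 (2R,4E)-2-[(2,2-diphenylethoxy)carbonyl]-2,5,9-trimethyldeca-4,8-dienoic acid, via trimethylsilyl ester 29 (not isolated)
Conditions: TMSOTf, 2,6-lutidine, CH2Cl2, 0 °C; aqueous work-up at pH 4
Reagents that add atoms: none
Why: Silyl triflate-mediated cleavage of the tert-butyl ester (O-silylation, loss of the tert-butyl cation as isobutene, hydrolysis of silyl ester 29 on work-up) under buffered non-protic conditions that avoid acid-induced lactonisation or cyclisation of the geranyl chain and leave the primary ester alone; no bond at the stereocentre is broken and the descriptor becomes R only through a priority switch.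

Step 16
Reactants: 30 (2R,4E)-2-[(2,2-diphenylethoxy)carbonyl]-2,5,9-trimethyldeca-4,8-dienoic acid; 31 acetylacetone (pentane-2,4-dione)
Product: 34 (4R)-2-acetyl-4-[(2E)-3,7-dimethylocta-2,6-dien-1-yl]-3,5-dihydroxy-4-methylcyclohexa-2,5-dien-1-one, via acyl imidazole 32 (not isolated), via triketo ester 33 (not isolated)
Conditions: CDI, THF, rt; added at −78 °C to the dianion of 31 (3.5 equiv, from 31 and LDA (LiN(i-Pr)2), THF, 0 °C), then → rt and 40 °C; cold 1 M HCl work-up
Reagents that add atoms: none
Why: Acyl imidazole 32 acylates the terminal carbon of the acetylacetone dianion (1,3-diketone dianion acylation) to triketo ester 33, whose central acidic methylene then attacks the remaining ester in a 6-exo Claisen (Dieckmann-type) cyclisation, the mode by which triketo esters close to acylphloroglucinols; the acid-derived carbonyl ends up beside the unsubstituted ring carbon and the ester carbonyl beside the acetyl-bearing one, so the configuration of 30 becomes that of (R)-34 without any bond at the quaternary centre being broken.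

Step 17
Reactants: 34 (4R)-2-acetyl-4-[(2E)-3,7-dimethylocta-2,6-dien-1-yl]-3,5-dihydroxy-4-methylcyclohexa-2,5-dien-1-one; 23 1-[3-[(8-butanoyl-5,7-dihydroxy-2,2-dimethyl-2H-chromen-6-yl)methyl]-2,4,6-trihydroxyphenyl]butan-1-one
Product: 37 (4R)-2-acetyl-6-[[3-butanoyl-5-[(8-butanoyl-5,7-dihydroxy-2,2-dimethyl-2H-chromen-6-yl)methyl]-2,4,6-trihydroxyphenyl]methyl]-4-[(2E)-3,7-dimethylocta-2,6-dien-1-yl]-3,5-dihydroxy-4-methylcyclohexa-2,5-dien-1-one, via Mannich base 35 (not isolated), via methylene trione 36 (not isolated)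
Conditions: CH2=NMe2+ I− (1.05 equiv), NaOAc, MeCN, 0 °C → rt; then 23 (1.2 equiv), 60 °C
Reagents that add atoms: dimethylmethyleneiminium iodide, C=[N+](C)C.[I-]
Why: Mannich reaction at the one free enolic carbon of 34 gives 35, which on warming loses dimethylamine to the 2-methylene-1,3-dione 36, and the free ring-B carbon of 23 adds to it (Michael-type Friedel–Crafts alkylation) to form the second methylene bridge; pre-forming the Mannich base directs the CH2 unit to ring A and avoids symmetric dimers, and the mild buffered conditions should leave the quaternary stereocentre, the first bridge and the geranyl chain untouched.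

**Compound list**

1 | methyl methoxyacetate | COCC(=O)OC | starting material
2 | lithium 3-methoxyprop-1-yn-1-olate | COCC#C[O-].[Li+] | intermediate (not isolated)
3 | triisopropyl[(3-methoxyprop-1-yn-1-yl)oxy]silane | COCC#CO[Si](C(C)C)(C(C)C)C(C)C | intermediate
4 | 4,4-dichloro-2-(methoxymethyl)-3-(triisopropylsilyloxy)cyclobut-2-en-1-one | COCC1=C(O[Si](C(C)C)(C(C)C)C(C)C)C(Cl)(Cl)C1=O | intermediate
5 | 2-(methoxymethyl)-3-(triisopropylsilyloxy)cyclobut-2-en-1-one | O=C1CC(O[Si](C(C)C)(C(C)C)C(C)C)=C1COC | intermediate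
6 | ethyl 4-methylpent-3-enoate | CCOC(=O)CC=C(C)C | starting material
7 | lithium 5-methylhex-4-en-1-yn-1-olate | CC(C)=CCC#C[O-].[Li+] | intermediate (not isolated)
8 | triisopropyl[(5-methylhex-4-en-1-yn-1-yl)oxy]silane | CC(C)=CCC#CO[Si](C(C)C)(C(C)C)C(C)C | intermediate
9 | 2-(methoxymethyl)-3-(triisopropylsilyloxy)buta-1,3-dien-1-one | C=C(O[Si](C(C)C)(C(C)C)C(C)C)C(COC)=C=O | intermediate (not isolated)
10 | 4-(methoxymethyl)-2-(3-methylbut-2-en-1-yl)-3-(triisopropylsilyloxy)-4-[1-(triisopropylsilyloxy)ethenyl]cyclobut-2-en-1-one (racemic) | O=C1C(CC=C(C)C)=C(O[Si](C(C)C)(C(C)C)C(C)C)C1(COC)C(=C)O[Si](C(C)C)(C(C)C)C(C)C | intermediate (not isolated)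
11 | 4-(methoxymethyl)-2-(3-methylbut-2-en-1-yl)-3,5-bis(triisopropylsilyloxy)hexa-1,3,5-trien-1-one, ketene and vinyl ends cis | O=C=C(CC=C(C)C)/C(O[Si](C(C)C)(C(C)C)C(C)C)=C(/COC)C(O[Si](C(C)C)(C(C)C)C(C)C)=C | intermediate (not isolated)
12 | 4-(methoxymethyl)-2-(3-methylbut-2-en-1-yl)-3,5-bis(triisopropylsilyloxy)cyclohexa-2,4-dien-1-one | O=C1CC(O[Si](C(C)C)(C(C)C)C(C)C)=C(COC)C(O[Si](C(C)C)(C(C)C)C(C)C)=C1CC=C(C)C | intermediate (not isolated)
13 | 4-(methoxymethyl)-2-(3-methylbut-2-en-1-yl)-3,5-bis(triisopropylsilyloxy)phenol | Oc1cc(O[Si](C(C)C)(C(C)C)C(C)C)c(COC)c(O[Si](C(C)C)(C(C)C)C(C)C)c1CC=C(C)C | intermediate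
14 | 4-(methoxymethyl)-2-(3-methylbut-2-en-1-yl)-3,5-bis(triisopropylsilyloxy)phenyl butanoate | CCCC(=O)Oc1cc(O[Si](C(C)C)(C(C)C)C(C)C)c(COC)c(O[Si](C(C)C)(C(C)C)C(C)C)c1CC=C(C)C | intermediate
15 | 1-[2-hydroxy-5-(methoxymethyl)-3-(3-methylbut-2-en-1-yl)-4,6-bis(triisopropylsilyloxy)phenyl]butan-1-one | CCCC(=O)c1c(O)c(CC=C(C)C)c(O[Si](C(C)C)(C(C)C)C(C)C)c(COC)c1O[Si](C(C)C)(C(C)C)C(C)C | intermediate
16 | 1-[6-(methoxymethyl)-2,2-dimethyl-3-(phenylselanyl)-5,7-bis(triisopropylsilyloxy)chroman-8-yl]butan-1-one (racemic) | CCCC(=O)c1c(O[Si](C(C)C)(C(C)C)C(C)C)c(COC)c(O[Si](C(C)C)(C(C)C)C(C)C)c2CC([Se]c3ccccc3)C(C)(C)Oc12 | intermediate (not isolated)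
17 | 1-[6-(methoxymethyl)-2,2-dimethyl-3-(phenylseleninyl)-5,7-bis(triisopropylsilyloxy)chroman-8-yl]butan-1-one (racemic) | CCCC(=O)c1c(O[Si](C(C)C)(C(C)C)C(C)C)c(COC)c(O[Si](C(C)C)(C(C)C)C(C)C)c2CC([Se](=O)c3ccccc3)C(C)(C)Oc12 | intermediate (not isolated)
18 | 1-[6-(methoxymethyl)-2,2-dimethyl-5,7-bis(triisopropylsilyloxy)-2H-chromen-8-yl]butan-1-one | CCCC(=O)c1c(O[Si](C(C)C)(C(C)C)C(C)C)c(COC)c(O[Si](C(C)C)(C(C)C)C(C)C)c2C=CC(C)(C)Oc12 | intermediate
19 | 1-[5,7-dihydroxy-6-(methoxymethyl)-2,2-dimethyl-2H-chromen-8-yl]butan-1-one | CCCC(=O)c1c(O)c(COC)c(O)c2C=CC(C)(C)Oc12 | intermediate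
20 | phloroglucinol | Oc1cc(O)cc(O)c1 | starting material
21 | 1-(2,4,6-trihydroxyphenyl)butan-1-one | CCCC(=O)c1c(O)cc(O)cc1O | intermediate
22 | 8-butanoyl-7-hydroxy-2,2-dimethyl-6-methylidene-2H-chromen-5(6H)-one | CCCC(=O)C1=C(O)C(=C)C(=O)C2=C1OC(C)(C)C=C2 | intermediate (not isolated)
23 | 1-[3-[(8-butanoyl-5,7-dihydroxy-2,2-dimethyl-2H-chromen-6-yl)methyl]-2,4,6-trihydroxyphenyl]butan-1-one | CCCC(=O)c1c(O)cc(O)c(Cc2c(O)c3c(c(C(=O)CCC)c2O)OC(C)(C)C=C3)c1O | intermediate
24 | 2,2,5-trimethyl-1,3-dioxane-4,6-dione | CC1C(=O)OC(C)(C)OC1=O | starting material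
25 | 3-tert-butoxy-2-methyl-3-oxopropanoic acid (racemic) | CC(C(=O)O)C(=O)OC(C)(C)C | intermediate
26 | 1-tert-butyl 3-(2,2-diphenylethyl) 2-methylpropanedioate (racemic) | CC(C(=O)OC(C)(C)C)C(=O)OCC(c1ccccc1)c1ccccc1 | intermediate
27 | geranyl bromide, (2E)-1-bromo-3,7-dimethylocta-2,6-diene | BrC/C=C(\C)CCC=C(C)C | starting material
28 | 1-tert-butyl 3-(2,2-diphenylethyl) (2S)-2-[(2E)-3,7-dimethylocta-2,6-dien-1-yl]-2-methylpropanedioate | CC(C)(C)OC(=O)[C@@](C)(C/C=C(\C)CCC=C(C)C)C(=O)OCC(c1ccccc1)c1ccccc1 | intermediate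
29 | 1-(2,2-diphenylethyl) 3-trimethylsilyl (2S)-2-[(2E)-3,7-dimethylocta-2,6-dien-1-yl]-2-methylpropanedioate | C[Si](C)(C)OC(=O)[C@@](C)(C/C=C(\C)CCC=C(C)C)C(=O)OCC(c1ccccc1)c1ccccc1 | intermediate (not isolated)
30 | (2R,4E)-2-[(2,2-diphenylethoxy)carbonyl]-2,5,9-trimethyldeca-4,8-dienoic acid | OC(=O)[C@@](C)(C/C=C(\C)CCC=C(C)C)C(=O)OCC(c1ccccc1)c1ccccc1 | intermediate
31 | acetylacetone (pentane-2,4-dione) | CC(=O)CC(C)=O | starting material
32 | 2,2-diphenylethyl (2R,4E)-2-(imidazole-1-carbonyl)-2,5,9-trimethyldeca-4,8-dienoate | O=C(n1ccnc1)[C@@](C)(C/C=C(\C)CCC=C(C)C)C(=O)OCC(c1ccccc1)c1ccccc1 | intermediate (not isolated)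
33 | 2,2-diphenylethyl (2R,4E)-2-(3,5-dioxohexanoyl)-2,5,9-trimethyldeca-4,8-dienoate | CC(=O)CC(=O)CC(=O)[C@@](C)(C/C=C(\C)CCC=C(C)C)C(=O)OCC(c1ccccc1)c1ccccc1 | intermediate (not isolated)
34 | (4R)-2-acetyl-4-[(2E)-3,7-dimethylocta-2,6-dien-1-yl]-3,5-dihydroxy-4-methylcyclohexa-2,5-dien-1-one | O=C1C=C(O)[C@@](C)(C/C=C(\C)CCC=C(C)C)C(O)=C1C(C)=O | intermediate
35 | (4R)-2-acetyl-6-[(dimethylamino)methyl]-4-[(2E)-3,7-dimethylocta-2,6-dien-1-yl]-3,5-dihydroxy-4-methylcyclohexa-2,5-dien-1-one | CN(C)CC1=C(O)[C@@](C)(C/C=C(\C)CCC=C(C)C)C(O)=C(C(C)=O)C1=O | intermediate (not isolated)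
36 | (4S)-2-acetyl-4-[(2E)-3,7-dimethylocta-2,6-dien-1-yl]-3-hydroxy-4-methyl-6-methylidenecyclohex-2-ene-1,5-dione (same spatial arrangement as 34; descriptor changes by priority only) | C=C1C(=O)[C@@](C)(C/C=C(\C)CCC=C(C)C)C(O)=C(C(C)=O)C1=O | intermediate (not isolated)
37 | (4R)-2-acetyl-6-[[3-butanoyl-5-[(8-butanoyl-5,7-dihydroxy-2,2-dimethyl-2H-chromen-6-yl)methyl]-2,4,6-trihydroxyphenyl]methyl]-4-[(2E)-3,7-dimethylocta-2,6-dien-1-yl]-3,5-dihydroxy-4-methylcyclohexa-2,5-dien-1-one | CCCC(=O)c1c(O)c(CC2=C(O)[C@@](C)(C/C=C(\C)CCC=C(C)C)C(O)=C(C(C)=O)C2=O)c(O)c(Cc2c(O)c3c(c(C(=O)CCC)c2O)OC(C)(C)C=C3)c1O | target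

**Totals**

Total step count: 17.
Longest linear sequence: 10 steps (steps 1, 2, 3, 5, 6, 7, 8, 9, 11, 17, from methyl methoxyacetate).

**Steps most likely to fail, with fallbacks**

Step 5. The 3-siloxy group stabilises the cyclobutenone as a vinylogous ester, so ring opening may need temperatures at which the siloxyalkyne rearranges by silyl shift, or at which the vinylketene dimerises or acylates the phenol faster than it is trapped. The fallback builds ring C by classical phloroglucinol chemistry and gives up the built-in oxygen differentiation. It sets out from 21, which is condensed with 3-methylbut-2-enal (ethylenediammonium diacetate, toluene, reflux; aldol condensation then oxa-6π closure) to give 1-(5,7-dihydroxy-2,2-dimethyl-2H-chromen-8-yl)butan-1-one F1, to be separated from its 6-butanoyl regioisomer. Aminomethylation at the one free ring carbon with dimethylmethyleneiminium iodide gives 1-[6-[(dimethylamino)methyl]-5,7-dihydroxy-2,2-dimethyl-2H-chromen-8-yl]butan-1-one F2. Heating F2 with excess 21 in dioxane releases the same o-quinone methide 22, and the route is rejoined at 23.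

Step 7. The radical pair may escape the solvent cage and return phenol 13, or the light may be absorbed unproductively once the ketone builds up, so conversion stalls. The fallback introduces the acyl group by ortho-formylation and chain extension. It sets out from 13, which is formylated at C8 with MgCl2, Et3N and paraformaldehyde in MeCN at reflux to give 2-hydroxy-5-(methoxymethyl)-3-(3-methylbut-2-en-1-yl)-4,6-bis(triisopropylsilyloxy)benzaldehyde F3. Addition of n-PrMgBr gives 1-[2-hydroxy-5-(methoxymethyl)-3-(3-methylbut-2-en-1-yl)-4,6-bis(triisopropylsilyloxy)phenyl]butan-1-ol F4, and oxidation of the benzylic alcohol with MnO2 rejoins the route at 15.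

Step 16. The hindered acyl imidazole may react sluggishly with the dianion, or the non-enolisable β-keto ester may fragment by retro-Claisen cleavage before the ring closes. The fallback makes ring A by dearomatising alkylation and gives up the asymmetric step. It sets out from 27, which C-alkylates 2,4,6-trihydroxy-3-methylacetophenone F5 (commercial, or from 2-methylphloroglucinol by Friedel–Crafts acetylation) with NaOMe in MeOH at 0 °C at the methyl-bearing carbon. This gives racemic 2-acetyl-4-[(2E)-3,7-dimethylocta-2,6-dien-1-yl]-3,5-dihydroxy-4-methylcyclohexa-2,5-dien-1-one F6, to be separated from the ring-geranylated aromatic isomer. Resolution of F6 by preparative chromatography on a chiral stationary phase rejoins the route at 34.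

Further compounds
F1 | step 5 | 1-(5,7-dihydroxy-2,2-dimethyl-2H-chromen-8-yl)butan-1-one | CCCC(=O)c1c(O)cc(O)c2C=CC(C)(C)Oc12
F2 | step 5 | 1-[6-[(dimethylamino)methyl]-5,7-dihydroxy-2,2-dimethyl-2H-chromen-8-yl]butan-1-one | CCCC(=O)c1c(O)c(CN(C)C)c(O)c2C=CC(C)(C)Oc12
F3 | step 7 | 2-hydroxy-5-(methoxymethyl)-3-(3-methylbut-2-en-1-yl)-4,6-bis(triisopropylsilyloxy)benzaldehyde | O=Cc1c(O)c(CC=C(C)C)c(O[Si](C(C)C)(C(C)C)C(C)C)c(COC)c1O[Si](C(C)C)(C(C)C)C(C)C
F4 | step 7 | 1-[2-hydroxy-5-(methoxymethyl)-3-(3-methylbut-2-en-1-yl)-4,6-bis(triisopropylsilyloxy)phenyl]butan-1-ol (racemic) | CCCC(O)c1c(O)c(CC=C(C)C)c(O[Si](C(C)C)(C(C)C)C(C)C)c(COC)c1O[Si](C(C)C)(C(C)C)C(C)C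
F5 | step 16 | 2,4,6-trihydroxy-3-methylacetophenone | CC(=O)c1c(O)cc(O)c(C)c1O
F6 | step 16 | racemic 2-acetyl-4-[(2E)-3,7-dimethylocta-2,6-dien-1-yl]-3,5-dihydroxy-4-methylcyclohexa-2,5-dien-1-one | O=C1C=C(O)C(C)(C/C=C(\C)CCC=C(C)C)C(O)=C1C(C)=O
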